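**Strategy.** The flavanone is disconnected across ring A. Its six atoms C4a, C5, C6, C7, C8 and C8a, with the oxygens on C5 and C7, are built in one operation on the C4a=C8a double bond (C5=C6 of the monocycle) of a (2R,3S)-2,3-diaryl-2,3-dihydropyran-4-one, the future ring C. The two stereocentres of that pyranone are set earlier by an asymmetric hetero-Diels–Alder reaction. The key step is a Diels–Alder benzannulation with an acetoacetate-derived 1-methoxy-1,3-bis(silyloxy)diene: it forms C8–C8a and C4a–C5, then aromatises by loss of a C4a leaving group and methanol. The precursor is the MOM-protected pyranone carrying a phenylsulfinyl group on C5 and an aryl iodide for the closing Heck coupling.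

Key step: step 12

Assumption: the target is read from the SMILES as the 2,3-trans isomer, (2R,3S).
Assumption: the titanium catalyst made from (R)-BINOL is taken to direct the nucleophile to the Re face of an aromatic aldehyde; if the opposite sense is found, (S)-BINOL is used.
Remark: MOM = methoxymethyl; BINOL = 1,1'-bi-2-naphthol; fod = 6,6,7,7,8,8,8-heptafluoro-2,2-dimethyloctane-3,5-dionate; pyranone positions C5 and C6 become C4a and C8a of the chromanone.

**Route**

Step 1
Reactants: 1 2-(2-hydroxyphenyl)acetic acid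
Product: 2 2-(2-hydroxy-5-iodophenyl)acetic acid
Conditions: NIS (1.05 equiv), TsOH·H2O (10 mol%), MeCN, 0 °C → rt
Reagents that add atoms: N-iodosuccinimide, O=C1CCC(=O)N1I
Why: Electrophilic aromatic iodination directed para to the free phenol (C5); an iodide is chosen over a bromide so that the late Heck coupling can run at low temperature.

Step 2
Reactants: 2 2-(2-hydroxy-5-iodophenyl)acetic acid
Product: 3 methoxymethyl 2-[5-iodo-2-(methoxymethoxy)phenyl]acetate
Conditions: MOMCl (2.5 equiv), i-Pr2NEt (3 equiv), CH2Cl2, 0 °C → rt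
Reagents that add atoms: chloromethyl methyl ether, COCCl
Why: Williamson-type O-alkylation of phenol and carboxylate in one operation, which masks both acidic groups and makes the acid an activated acyloxymethyl ester.

Step 3
Reactants: 3 methoxymethyl 2-[5-iodo-2-(methoxymethoxy)phenyl]acetate
Product: 4 2-[5-iodo-2-(methoxymethoxy)phenyl]-N-methoxy-N-methylacetamide
Conditions: Me(MeO)NH·HCl (1.5 equiv), i-PrMgCl (3.0 equiv), THF, −20 °C; then 3, −20 → 0 °C
Reagents that add atoms: N,O-dimethylhydroxylamine hydrochloride, CNOC.Cl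
Why: Ester aminolysis by the preformed chloromagnesium amide; the amide base is made before 3 is added, so no i-PrMgCl remains to exchange with the aryl iodide, and the aryl MOM ether is inert to base.

Step 4
Reactants: 4 2-[5-iodo-2-(methoxymethoxy)phenyl]-N-methoxy-N-methylacetamide; 5 ethynylmagnesium bromide
Product: 6 1-[5-iodo-2-(methoxymethoxy)phenyl]but-3-yn-2-one
Conditions: 5 (2.5 equiv), THF, 0 °C; inverse quench into cold aq. NaHSO4
Reagents that add atoms: none
Why: Weinreb ketone synthesis: the N-methoxy-N-methylamide takes up one acetylide only, the weakly basic acetylide leaves the benzylic position and the aryl iodide alone, and the acidic quench keeps the liberated amine from adding to the ynone.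

Step 5
Reactants: 6 1-[5-iodo-2-(methoxymethoxy)phenyl]but-3-yn-2-one
Product: 7 (E)-1-[5-iodo-2-(methoxymethoxy)phenyl]-4-methoxybut-3-en-2-one
Conditions: MeOH (5 equiv), DABCO (10 mol%), CH2Cl2, 0 °C → rt
Reagents that add atoms: methanol, CO
Why: Amine-catalysed oxa-Michael addition of methanol to the terminal ynone, which should give the more stable (E)-β-methoxy enone.

Step 6
Reactants: 7 (E)-1-[5-iodo-2-(methoxymethoxy)phenyl]-4-methoxybut-3-en-2-one
Product: 9 triethyl{[(1Z,3E)-1-[5-iodo-2-(methoxymethoxy)phenyl]-4-methoxybuta-1,3-dien-2-yl]oxy}silane, via lithium dienolate 8 (not isolated)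
Conditions: LiN(SiMe3)2 (1.1 equiv), THF, −78 °C; Et3SiCl (1.2 equiv), −78 → 0 °C; non-aqueous work-up
Reagents that add atoms: chlorotriethylsilane, CC[Si](Cl)(CC)CC
Why: Enolisation at the only enolisable carbon (the benzylic CH2) and O-silylation give the 1-methoxy-3-silyloxy diene with the (Z)-enol ether expected for an aryl-conjugated enolate; the basic conditions spare the MOM ether.

Step 7
Reactants: 10 4-hydroxybenzaldehyde
Product: 11 4-(methoxymethoxy)benzaldehyde
Conditions: MOMCl (1.3 equiv), i-Pr2NEt (1.5 equiv), CH2Cl2, 0 °C → rt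
Reagents that add atoms: chloromethyl methyl ether, COCCl
Why: Williamson-type O-alkylation of the phenol.

Step 8
Reactants: 9 triethyl{[(1Z,3E)-1-[5-iodo-2-(methoxymethoxy)phenyl]-4-methoxybuta-1,3-dien-2-yl]oxy}silane; 11 4-(methoxymethoxy)benzaldehyde
Product: 13 (2R,3S)-3-[5-iodo-2-(methoxymethoxy)phenyl]-2-[4-(methoxymethoxy)phenyl]-2,3-dihydro-4H-pyran-4-one, via silylated aldol adduct 12 (not isolated)
Conditions: (R)-BINOL (20 mol%), Ti(OiPr)4 (10 mol%), 4 Å MS, Et2O, −20 °C → rt; then TFA (0.3 equiv), CH2Cl2, 0 °C → rt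
Reagents that add atoms: none
Why: Formal hetero-Diels–Alder reaction by the Mukaiyama aldol–cyclisation pathway: the chiral titanium BINOLate should deliver the aryl-bearing diene terminus to the Re face of the aldehyde and so set C2 as R; acid then closes the ring with loss of methanol, and C3, benzylic and α to the ketone, equilibrates under the same acid to the trans-diequatorial (3S) arrangement.

Step 9
Reactants: 13 (2R,3S)-3-[5-iodo-2-(methoxymethoxy)phenyl]-2-[4-(methoxymethoxy)phenyl]-2,3-dihydro-4H-pyran-4-one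
Product: 15 (2R,3S)-3-[5-iodo-2-(methoxymethoxy)phenyl]-2-[4-(methoxymethoxy)phenyl]-5-(phenylsulfanyl)-2,3-dihydro-4H-pyran-4-one, via chloro sulfide adduct 14 (not isolated)
Conditions: PhSCl (1.1 equiv), CH2Cl2, −78 → −20 °C; then Et3N (1.5 equiv), −20 → 0 °C
Reagents that add atoms: benzenesulfenyl chloride, ClSc1ccccc1
Why: Electrophilic sulfenylation of the enol-ether carbon C5 (addition of PhSCl across C5=C6, then dehydrochlorination of the α-chloro ether); the alkoxyarene rings are far less nucleophilic at this temperature, and brief cold Et3N should not enolise C3.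

Step 10
Reactants: 15 (2R,3S)-3-[5-iodo-2-(methoxymethoxy)phenyl]-2-[4-(methoxymethoxy)phenyl]-5-(phenylsulfanyl)-2,3-dihydro-4H-pyran-4-one
Product: 16 (2R,3S)-3-[5-iodo-2-(methoxymethoxy)phenyl]-2-[4-(methoxymethoxy)phenyl]-5-(phenylsulfinyl)-2,3-dihydro-4H-pyran-4-one (both epimers at sulfur)
Conditions: mCPBA (1.0 equiv), NaHCO3, CH2Cl2, −78 → −40 °C
Reagents that add atoms: 3-chloroperoxybenzoic acid, OOC(=O)c1cccc(Cl)c1
Why: Chemoselective oxidation of the sulfide to the sulfoxide; the electron-poor alkene, the aryl iodide and the MOM ethers should be untouched, and both sulfur epimers serve equally because sulfur is lost in step 12.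

Step 11
Reactants: 17 methyl acetoacetate
Product: 19 1-methoxy-1,3-bis(trimethylsilyloxy)buta-1,3-diene, via mono(silyl) enol ether 18 (not isolated)
Conditions: TMSOTf (2.2 equiv), Et3N (2.5 equiv), Et2O, 0 °C → rt; distilled
Reagents that add atoms: trimethylsilyl trifluoromethanesulfonate, C[Si](C)(C)OS(=O)(=O)C(F)(F)F
Why: Twofold soft enolisation and O-silylation, first of the ketone and then, after γ-deprotonation, of the ester carbonyl; the ketene acetal geometry is immaterial.

Step 12
Reactants: 16 (2R,3S)-3-[5-iodo-2-(methoxymethoxy)phenyl]-2-[4-(methoxymethoxy)phenyl]-5-(phenylsulfinyl)-2,3-dihydro-4H-pyran-4-one; 19 1-methoxy-1,3-bis(trimethylsilyloxy)buta-1,3-diene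
Product: 23 (2R,3S)-5,7-dihydroxy-3-[5-iodo-2-(methoxymethoxy)phenyl]-2-[4-(methoxymethoxy)phenyl]chroman-4-one, via cis-fused cycloadduct 20 (not isolated), via dienyl ketal 21 (not isolated), via bis(trimethylsilyl) ether 22 (not isolated)
Conditions: 19 (3 equiv), Eu(fod)3 (10 mol%), PhMe, 0 °C → rt; then 90 °C; then aq. citric acid, THF–MeOH, rt
Reagents that add atoms: none
Why: Proposed new method: the CH2 terminus of diene 19, its most nucleophilic carbon, should attack pyranone C6 (the future C8a), the one carbon β to both the C4 carbonyl and the sulfinyl group, and the ketene-acetal carbon should then close onto the sulfur-bearing C5 (future C4a), a concerted but strongly asynchronous [4+2] cycloaddition that forms C8–C8a and C4a–C5 and closes the six-membered ring A in the Diels–Alder mode, with Eu(fod)3 chelating the β-keto sulfoxide to lower the LUMO. The closest known reaction type is the Diels–Alder addition and aromatisation of 1-alkoxy-1,3-bis(silyloxy)dienes with haloquinones, sulfinylquinones and chromones carrying an acceptor on C3; a vinylogous ester of this kind has not been used as the dienophile. A phenylsulfinyl group is preferred to a halogen on C4a for two reasons: it is the stronger acceptor, which offsets the donor oxygen on C8a, and the angular C8a–H of a suprafacial adduct is neither acidic nor anti to the C4a substituent, so that only a group leaving by thermal syn-elimination matches this geometry. Warming should therefore expel benzenesulfenic acid from 20 to give the C4a=C8a alkene 21, 1,4-loss of methanol (C5–OMe with C8–H) aromatises ring A to 22, and mild aqueous acid frees the 5- and 7-hydroxyls from their trimethylsilyl ethers. No stereocentre is formed, and C2 and C3 are not touched because the medium stays free of base and C3 would in any case return to the trans arrangement. The selectivity needed is the orientation of the diene, which the push–pull polarisation of the alkene secures (C8a electrophilic, C4a carrying both acceptors); what remains uncertain is whether the oxygen-substituted alkene is electrophilic enough and whether addition stops after the first bond.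

Step 13
Reactants: 24 2,4-dihydroxybenzaldehyde
Product: 25 2,4-bis(methoxymethoxy)benzaldehyde
Conditions: NaH (2.5 equiv), MOMCl (2.5 equiv), DMF, 0 °C → rt
Reagents that add atoms: chloromethyl methyl ether, COCCl
Why: Williamson-type O-alkylation; the strong base is needed to alkylate the hydrogen-bonded ortho hydroxyl as well.

Step 14
Reactants: 25 2,4-bis(methoxymethoxy)benzaldehyde; 26 vinylmagnesium bromide
Product: 27 1-[2,4-bis(methoxymethoxy)phenyl]prop-2-en-1-ol (racemic)
Conditions: 26 (1.3 equiv), THF, −78 → 0 °C; aq. NH4Cl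
Reagents that add atoms: none
Why: Grignard 1,2-addition to the aldehyde; the new carbinol centre is removed in the next step.

Step 15
Reactants: 27 1-[2,4-bis(methoxymethoxy)phenyl]prop-2-en-1-ol
Product: 28 1-[2,4-bis(methoxymethoxy)phenyl]prop-2-en-1-one
Conditions: DMP (1.2 equiv), NaHCO3, CH2Cl2, 0 °C → rt; used at once
Reagents that add atoms: none
Why: Dess–Martin oxidation of the allylic, benzylic alcohol under buffered neutral conditions; the ortho MOM ether prevents intramolecular oxa-Michael closure of the vinyl ketone.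

Step 16
Reactants: 23 (2R,3S)-5,7-dihydroxy-3-[5-iodo-2-(methoxymethoxy)phenyl]-2-[4-(methoxymethoxy)phenyl]chroman-4-one; 28 1-[2,4-bis(methoxymethoxy)phenyl]prop-2-en-1-one
Product: 29 (2R,3S)-3-{5-[(1E)-3-[2,4-bis(methoxymethoxy)phenyl]-3-oxoprop-1-en-1-yl]-2-(methoxymethoxy)phenyl}-5,7-dihydroxy-2-[4-(methoxymethoxy)phenyl]chroman-4-one
Conditions: 28 (2 equiv), Pd(OAc)2 (5 mol%), n-Bu4NCl (1 equiv), NaHCO3 (2.5 equiv), DMF, 50 °C
Reagents that add atoms: none
Why: Heck reaction (oxidative addition of the aryl iodide to zerovalent palladium, insertion of the vinyl ketone, syn β-hydride elimination to the (E)-enone); the iodide allows 50 °C and a weak base, and deprotonation of the acidic 7-OH turns the ketone into a vinylogous carboxylate, which should lower the acidity of C3–H and so protect C2 and C3.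

Step 17
Reactants: 29 (2R,3S)-3-{5-[(1E)-3-[2,4-bis(methoxymethoxy)phenyl]-3-oxoprop-1-en-1-yl]-2-(methoxymethoxy)phenyl}-5,7-dihydroxy-2-[4-(methoxymethoxy)phenyl]chroman-4-one
Product: 30 (2R,3S)-3-{5-[(1E)-3-(2,4-dihydroxyphenyl)-3-oxoprop-1-en-1-yl]-2-hydroxyphenyl}-5,7-dihydroxy-2-(4-hydroxyphenyl)chroman-4-one
Conditions: 3 M aq. HCl, MeOH–THF, 45 °C
Reagents that add atoms: none
Why: Acid-catalysed acetal exchange removes all four MOM groups as dimethoxymethane; no base is present, acid can only return C3 to the trans arrangement, and the chalcone is not expected to close to a flavanone under brief acid treatment.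

**Compound list**

1 | 2-(2-hydroxyphenyl)acetic acid | O=C(O)Cc1ccccc1O | starting material
2 | 2-(2-hydroxy-5-iodophenyl)acetic acid | O=C(O)Cc1cc(I)ccc1O | intermediate
3 | methoxymethyl 2-[5-iodo-2-(methoxymethoxy)phenyl]acetate | COCOC(=O)Cc1cc(I)ccc1OCOC | intermediate
4 | 2-[5-iodo-2-(methoxymethoxy)phenyl]-N-methoxy-N-methylacetamide | CON(C)C(=O)Cc1cc(I)ccc1OCOC | intermediate
5 | ethynylmagnesium bromide | C#C[Mg]Br | starting material
6 | 1-[5-iodo-2-(methoxymethoxy)phenyl]but-3-yn-2-one | C#CC(=O)Cc1cc(I)ccc1OCOC | intermediate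
7 | (E)-1-[5-iodo-2-(methoxymethoxy)phenyl]-4-methoxybut-3-en-2-one | CO/C=C/C(=O)Cc1cc(I)ccc1OCOC | intermediate
8 | lithium (1Z,3E)-1-[5-iodo-2-(methoxymethoxy)phenyl]-4-methoxybuta-1,3-dien-2-olate | CO/C=C/C(/O[Li])=C/c1cc(I)ccc1OCOC | intermediate
9 | triethyl{[(1Z,3E)-1-[5-iodo-2-(methoxymethoxy)phenyl]-4-methoxybuta-1,3-dien-2-yl]oxy}silane | CO/C=C/C(/O[Si](CC)(CC)CC)=C/c1cc(I)ccc1OCOC | intermediate
10 | 4-hydroxybenzaldehyde | O=Cc1ccc(O)cc1 | starting material
11 | 4-(methoxymethoxy)benzaldehyde | COCOc1ccc(C=O)cc1 | intermediate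
12 | (1E,5R)-4-[5-iodo-2-(methoxymethoxy)phenyl]-1-methoxy-5-[4-(methoxymethoxy)phenyl]-5-(triethylsilyloxy)pent-1-en-3-one (C4 epimers) | CO/C=C/C(=O)C(c1cc(I)ccc1OCOC)[C@@H](O[Si](CC)(CC)CC)c1ccc(OCOC)cc1 | intermediate
13 | (2R,3S)-3-[5-iodo-2-(methoxymethoxy)phenyl]-2-[4-(methoxymethoxy)phenyl]-2,3-dihydro-4H-pyran-4-one | Ic1ccc(OCOC)c([C@@H]2C(=O)C=CO[C@H]2c2ccc(OCOC)cc2)c1 | intermediate
14 | (2R,3S)-6-chloro-3-[5-iodo-2-(methoxymethoxy)phenyl]-2-[4-(methoxymethoxy)phenyl]-5-(phenylsulfanyl)oxan-4-one (C5 and C6 unassigned) | Ic1ccc(OCOC)c([C@@H]2C(=O)C(Sc3ccccc3)C(Cl)O[C@H]2c2ccc(OCOC)cc2)c1 | intermediate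
15 | (2R,3S)-3-[5-iodo-2-(methoxymethoxy)phenyl]-2-[4-(methoxymethoxy)phenyl]-5-(phenylsulfanyl)-2,3-dihydro-4H-pyran-4-one | Ic1ccc(OCOC)c([C@@H]2C(=O)C(Sc3ccccc3)=CO[C@H]2c2ccc(OCOC)cc2)c1 | intermediate
16 | (2R,3S)-3-[5-iodo-2-(methoxymethoxy)phenyl]-2-[4-(methoxymethoxy)phenyl]-5-(phenylsulfinyl)-2,3-dihydro-4H-pyran-4-one (both epimers at sulfur) | Ic1ccc(OCOC)c([C@@H]2C(=O)C(S(=O)c3ccccc3)=CO[C@H]2c2ccc(OCOC)cc2)c1 | intermediate
17 | methyl acetoacetate | COC(=O)CC(C)=O | starting material
18 | methyl 3-(trimethylsilyloxy)but-2-enoate | COC(=O)C=C(C)O[Si](C)(C)C | intermediate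
19 | 1-methoxy-1,3-bis(trimethylsilyloxy)buta-1,3-diene | C=C(O[Si](C)(C)C)/C=C(/OC)O[Si](C)(C)C | intermediate
20 | (2R,3S)-3-[5-iodo-2-(methoxymethoxy)phenyl]-5-methoxy-2-[4-(methoxymethoxy)phenyl]-4a-(phenylsulfinyl)-5,7-bis(trimethylsilyloxy)-2,3,4a,5,8,8a-hexahydro-4H-chromen-4-one (4a,8a-cis; new centres otherwise unassigned) | Ic1ccc(OCOC)c([C@@H]2C(=O)C3(S(=O)c4ccccc4)C(CC(O[Si](C)(C)C)=CC3(OC)O[Si](C)(C)C)O[C@H]2c2ccc(OCOC)cc2)c1 | intermediate
21 | (2R,3S)-3-[5-iodo-2-(methoxymethoxy)phenyl]-5-methoxy-2-[4-(methoxymethoxy)phenyl]-5,7-bis(trimethylsilyloxy)-2,3,5,8-tetrahydro-4H-chromen-4-one (C5 unassigned) | Ic1ccc(OCOC)c([C@@H]2C(=O)C3=C(CC(O[Si](C)(C)C)=CC3(OC)O[Si](C)(C)C)O[C@H]2c2ccc(OCOC)cc2)c1 | intermediate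
22 | (2R,3S)-3-[5-iodo-2-(methoxymethoxy)phenyl]-2-[4-(methoxymethoxy)phenyl]-5,7-bis(trimethylsilyloxy)chroman-4-one | Ic1ccc(OCOC)c([C@@H]2C(=O)c3c(O[Si](C)(C)C)cc(O[Si](C)(C)C)cc3O[C@H]2c2ccc(OCOC)cc2)c1 | intermediate
23 | (2R,3S)-5,7-dihydroxy-3-[5-iodo-2-(methoxymethoxy)phenyl]-2-[4-(methoxymethoxy)phenyl]chroman-4-one | Ic1ccc(OCOC)c([C@@H]2C(=O)c3c(O)cc(O)cc3O[C@H]2c2ccc(OCOC)cc2)c1 | intermediate
24 | 2,4-dihydroxybenzaldehyde | O=Cc1ccc(O)cc1O | starting material
25 | 2,4-bis(methoxymethoxy)benzaldehyde | COCOc1ccc(C=O)c(OCOC)c1 | intermediate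
26 | vinylmagnesium bromide | C=C[Mg]Br | starting material
27 | 1-[2,4-bis(methoxymethoxy)phenyl]prop-2-en-1-ol (racemic) | C=CC(O)c1ccc(OCOC)cc1OCOC | intermediate
28 | 1-[2,4-bis(methoxymethoxy)phenyl]prop-2-en-1-one | C=CC(=O)c1ccc(OCOC)cc1OCOC | intermediate
29 | (2R,3S)-3-{5-[(1E)-3-[2,4-bis(methoxymethoxy)phenyl]-3-oxoprop-1-en-1-yl]-2-(methoxymethoxy)phenyl}-5,7-dihydroxy-2-[4-(methoxymethoxy)phenyl]chroman-4-one | O=C(/C=C/c1ccc(OCOC)c([C@@H]2C(=O)c3c(O)cc(O)cc3O[C@H]2c2ccc(OCOC)cc2)c1)c1ccc(OCOC)cc1OCOC | intermediate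
30 | (2R,3S)-3-{5-[(1E)-3-(2,4-dihydroxyphenyl)-3-oxoprop-1-en-1-yl]-2-hydroxyphenyl}-5,7-dihydroxy-2-(4-hydroxyphenyl)chroman-4-one | O=C(/C=C/c1ccc(O)c([C@@H]2C(=O)c3c(O)cc(O)cc3O[C@H]2c2ccc(O)cc2)c1)c1ccc(O)cc1O | target

**Step count.** Total: 17 steps. Longest linear sequence: 12 steps (1, 2, 3, 4, 5, 6, 8, 9, 10, 12, 16, 17).

**Steps most likely to fail, with fallbacks**

1. Step 12 (proposed new method). The oxygen-substituted alkene may be too weak a dienophile. Addition may also stop after the first C–C bond and be followed by β-alkoxide ring opening, or the silyl ketene acetal may reduce the sulfoxide in a Pummerer-type process. The fallback brings in ring A ready-made by known deoxybenzoin chemistry. It sets out from amide 4: addition of 2,4,6-tris(methoxymethoxy)phenyllithium (from 1,3,5-tris(methoxymethoxy)benzene and n-BuLi, THF, 0 °C, then 4 at −78 °C) should give 2-[5-iodo-2-(methoxymethoxy)phenyl]-1-[2,4,6-tris(methoxymethoxy)phenyl]ethan-1-one F1. Dilute HCl in MeOH at 0 °C to rt, stopped at mono-cleavage, removes the hydrogen-bonded ortho MOM group first and should give 1-[2-hydroxy-4,6-bis(methoxymethoxy)phenyl]-2-[5-iodo-2-(methoxymethoxy)phenyl]ethan-1-one F2. Condensation of F2 with aldehyde 11 (piperidine, EtOH, reflux; aldol condensation, oxa-Michael closure, trans by equilibration) gives the racemic chromanone. Preparative HPLC on a chiral stationary phase separates it into (2R,3S)-3-[5-iodo-2-(methoxymethoxy)phenyl]-5,7-bis(methoxymethoxy)-2-[4-(methoxymethoxy)phenyl]chroman-4-one F3 and the unwanted (2S,3R)-3-[5-iodo-2-(methoxymethoxy)phenyl]-5,7-bis(methoxymethoxy)-2-[4-(methoxymethoxy)phenyl]chroman-4-one F4. Heck coupling of F3 with vinyl ketone 28 under the conditions of step 16 gives (2R,3S)-3-{5-[(1E)-3-[2,4-bis(methoxymethoxy)phenyl]-3-oxoprop-1-en-1-yl]-2-(methoxymethoxy)phenyl}-5,7-bis(methoxymethoxy)-2-[4-(methoxymethoxy)phenyl]chroman-4-one F5. The acid treatment of step 17 then removes all six MOM groups, and the fallback comes back to the route at target 30.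

2. Step 8. The hindered aryl-substituted silyl enol ether may add slowly to the electron-rich aldehyde, an uncatalysed or silyl-cation-catalysed background reaction may erode facial selectivity, and some MOM ether may be lost in the acid stage. The fallback replaces the catalytic reaction by a stoichiometric chiral boron aldol, a known way to dihydropyranones from β-alkoxyvinyl ketones. It sets out from ketone 7: enolisation with diisopinocampheylboron triflate and i-Pr2NEt (CH2Cl2, −78 °C; the antipode that leads to Re-face addition) and addition to aldehyde 11 should give (1E,5R)-5-hydroxy-4-[5-iodo-2-(methoxymethoxy)phenyl]-1-methoxy-5-[4-(methoxymethoxy)phenyl]pent-1-en-3-one F6. TFA in CH2Cl2 then closes the ring with loss of methanol and equilibrates C3, and the fallback comes back at pyranone 13.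

3. Step 16. Base may open the flavanone by retro-oxa-Michael reaction and so scramble C2; phenoxide may add to the vinyl ketone, or the vinyl ketone may polymerise. The fallback builds the enone without base. It sets out from iodide 23: Stille coupling with tributyl(vinyl)stannane (Pd(PPh3)4, PhMe, 90 °C) should give (2R,3S)-3-[5-ethenyl-2-(methoxymethoxy)phenyl]-5,7-dihydroxy-2-[4-(methoxymethoxy)phenyl]chroman-4-one F7. Olefin cross-metathesis of F7 with vinyl ketone 28 (second-generation Hoveyda–Grubbs catalyst, CH2Cl2, 40 °C) gives the (E)-enone, and the fallback comes back at 29.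

**Further compounds**

F1 | step 12 | 2-[5-iodo-2-(methoxymethoxy)phenyl]-1-[2,4,6-tris(methoxymethoxy)phenyl]ethan-1-one | COCOc1cc(OCOC)c(C(=O)Cc2cc(I)ccc2OCOC)c(OCOC)c1
F2 | step 12 | 1-[2-hydroxy-4,6-bis(methoxymethoxy)phenyl]-2-[5-iodo-2-(methoxymethoxy)phenyl]ethan-1-one | COCOc1cc(O)c(C(=O)Cc2cc(I)ccc2OCOC)c(OCOC)c1
F3 | step 12 | (2R,3S)-3-[5-iodo-2-(methoxymethoxy)phenyl]-5,7-bis(methoxymethoxy)-2-[4-(methoxymethoxy)phenyl]chroman-4-one | Ic1ccc(OCOC)c([C@@H]2C(=O)c3c(OCOC)cc(OCOC)cc3O[C@H]2c2ccc(OCOC)cc2)c1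
F4 | step 12 | (2S,3R)-3-[5-iodo-2-(methoxymethoxy)phenyl]-5,7-bis(methoxymethoxy)-2-[4-(methoxymethoxy)phenyl]chroman-4-one | Ic1ccc(OCOC)c([C@H]2C(=O)c3c(OCOC)cc(OCOC)cc3O[C@@H]2c2ccc(OCOC)cc2)c1
F5 | step 12 | (2R,3S)-3-{5-[(1E)-3-[2,4-bis(methoxymethoxy)phenyl]-3-oxoprop-1-en-1-yl]-2-(methoxymethoxy)phenyl}-5,7-bis(methoxymethoxy)-2-[4-(methoxymethoxy)phenyl]chroman-4-one | O=C(/C=C/c1ccc(OCOC)c([C@@H]2C(=O)c3c(OCOC)cc(OCOC)cc3O[C@H]2c2ccc(OCOC)cc2)c1)c1ccc(OCOC)cc1OCOC
F6 | step 8 | (1E,5R)-5-hydroxy-4-[5-iodo-2-(methoxymethoxy)phenyl]-1-methoxy-5-[4-(methoxymethoxy)phenyl]pent-1-en-3-one (mainly 4,5-syn) | CO/C=C/C(=O)C(c1cc(I)ccc1OCOC)[C@@H](O)c1ccc(OCOC)cc1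
F7 | step 16 | (2R,3S)-3-[5-ethenyl-2-(methoxymethoxy)phenyl]-5,7-dihydroxy-2-[4-(methoxymethoxy)phenyl]chroman-4-one | C=Cc1ccc(OCOC)c([C@@H]2C(=O)c3c(O)cc(O)cc3O[C@H]2c2ccc(OCOC)cc2)c1
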